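**Retrosynthetic overview**

1. Locants: C1 (CHOH), C2, C3 (CHOAc), C4(C15H3)=C5, C6 (lactone O), C7, C8 (O-2-methylbutanoyl), C9=C10(C14H3), lactone C11(=C13H2)–C12(=O). Target: 1S,3S,6S,7R,8R,2′R, 4Z,9Z, lactone 6,7-cis-fused.
2. Key disconnection C3–C4, closing the ten-membered ring last by a nickel-catalysed reductive allene–aldehyde coupling. Enabling feature: C4 is the methyl-bearing carbon of a cis ring alkene lying between the C3 carbinol and the lactone carbinol C6. The unit C6–CH=C(CH3)–CH(O)– is a (Z)-2-methylallylic alcohol, i.e. terminal allene C5=C4=C15H2 on C6 plus C3 aldehyde plus H, so C15, the 4Z alkene, C3 and the ring come from one event.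
3. The five-membered cis-lactone is formed first, by allylboration (C6–C7) of a protected 4-hydroxybut-2-ynal with an ester-bearing allylboronate that already carries C8 and its acyl group. The alkyne is then turned into the allene, and the methylene lactone is masked as its Me2NH adduct for the nickel step.
4. The allylboronate comes from the (Z)-enal C8–C3 by catalytic asymmetric propiolate addition (C8), trans-hydroalumination/iodination and Negishi borylmethylation. The enal comes from 3-silyloxypropanal by Midland reduction (C1) and anti-carbomagnesiation/iodination (9Z).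
5. End game: C3 acetylation, C1 desilylation, unmasking of the methylene lactone.

Key step: step 19

**Remarks (assumptions)**

- The (S,S)-ProPhenol/Me2Zn catalyst is taken to add the alkynyl group to the Si face of enal 8 (4R in 10); if its sense is the opposite, the (R,R)-ligand is used.
- The amine adducts 25–31 form as C11 epimers; both converge on 32, so C11 is left undefined in their SMILES.
- (R)-2-Methylbutanoic acid (12) and (S)-Alpine-Borane are taken as commercially available in enantiopure form.

**Route**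

Step 1
Reactants: 1 3-[(tert-butyldimethylsilyl)oxy]propanal; 2 ethynylmagnesium bromide
Product: 3 racemic 5-silyloxypent-1-yn-3-ol
Conditions: THF, −78 °C → 0 °C; aq. NH4Cl
Reagents that add atoms: none
Why: Grignard addition of the acetylide to the aldehyde; the carbinol (later C1) is formed racemic and is set in step 3.

Step 2
Reactants: 3 racemic 5-silyloxypent-1-yn-3-ol
Product: 4 5-silyloxypent-1-yn-3-one
Conditions: Dess–Martin periodinane, CH2Cl2, 0 °C → rt
Reagents that add atoms: none
Why: Dess–Martin oxidation of the secondary propargylic alcohol to the ynone, neutral enough for the silyl ether.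

Step 3
Reactants: 4 5-silyloxypent-1-yn-3-one
Product: 5 (S)-5-silyloxypent-1-yn-3-ol
Conditions: (S)-Alpine-Borane (1.5 equiv), neat, rt; then CH3CHO; then HOCH2CH2NH2, Et2O, 0 °C
Reagents that add atoms: none
Why: Midland reduction, in which the pinanyl borane transfers hydride in a boat-like six-membered transition state with the slim ethynyl group in the crowded position, should give the (S)-alcohol (C1) from the terminal ynone with the (S)-reagent.

Step 4
Reactants: 5 (S)-5-silyloxypent-1-yn-3-ol
Product: 6 (1Z,3S)-1-iodo-2-methyl-5-silyloxypent-1-en-3-ol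
Conditions: MeMgBr (3 equiv), CuI (20 mol %), THF, −20 °C → rt; then I2, −78 °C → 0 °C
Reagents that add atoms: methylmagnesium bromide, C[Mg]Br; iodine, II
Why: Copper-catalysed anti-carbomagnesiation of the magnesium alkoxide of the propargylic alcohol adds methyl to the internal alkyne carbon and magnesium to the terminal one within a five-membered chelate, and iodinolysis with retention should give the (Z)-alkenyl iodide, which fixes the C9=C10 geometry.

Step 5
Reactants: 6 (1Z,3S)-1-iodo-2-methyl-5-silyloxypent-1-en-3-ol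
Product: 7 (1Z,3S)-3,5-bis(silyloxy)-1-iodo-2-methylpent-1-ene
Conditions: TBSOTf, 2,6-lutidine, CH2Cl2, −78 °C → 0 °C
Reagents that add atoms: tert-butyldimethylsilyl trifluoromethanesulfonate, CC(C)(C)[Si](C)(C)OS(=O)(=O)C(F)(F)F
Why: Silyl triflate silylation of the hindered secondary allylic alcohol.

Step 6
Reactants: 7 (1Z,3S)-3,5-bis(silyloxy)-1-iodo-2-methylpent-1-ene
Product: 8 (2Z,4S)-4,6-bis(silyloxy)-3-methylhex-2-enal
Conditions: t-BuLi (2.1 equiv), Et2O, −78 °C; then DMF; H2O
Reagents that add atoms: N,N-dimethylformamide, CN(C)C=O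
Why: Iodine–lithium exchange and formylation of the alkenyllithium with DMF, both with retention of the alkene geometry.

Step 7
Reactants: 8 (2Z,4S)-4,6-bis(silyloxy)-3-methylhex-2-enal; 9 methyl propiolate
Product: 10 (4R)-γ-hydroxy ynoate
Conditions: (S,S)-ProPhenol (20 mol %), Me2Zn (3 equiv), Ph3P=O (40 mol %), 9 (3 equiv), toluene, 4 °C
Reagents that add atoms: none
Why: Catalytic asymmetric alkynylation of an enal with the dinuclear zinc–ProPhenol catalyst, a substrate class for which the alkynylzinc addition is face-selective, should set C8 (4R) under catalyst control, the remote C1 centre having little say.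

Step 8
Reactants: 10 (4R)-γ-hydroxy ynoate
Product: 11 (2Z)-α-iodo-γ-hydroxy enoate
Conditions: NaAlH2(OCH2CH2OMe)2 (Red-Al, 1.6 equiv), THF, −78 °C; then I2, −78 °C → −20 °C; aq. Rochelle salt
Reagents that add atoms: iodine, II
Why: Hydroxyl-directed trans-hydroalumination of the γ-hydroxy ynoate (hydride to the carbon next to the carbinol, aluminium to the ester-bearing carbon within a five-membered alkoxyaluminate) and iodinolysis with retention should give the α-iodo enoate with iodine cis to C8.

Step 9
Reactants: 11 (2Z)-α-iodo-γ-hydroxy enoate; 12 (R)-2-methylbutanoic acid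
Product: 13 α-iodo enoate 2-methylbutanoate
Conditions: N,N′-diisopropylcarbodiimide, DMAP (10 mol %), CH2Cl2, 0 °C
Reagents that add atoms: none
Why: Steglich esterification of the secondary alcohol; low temperature and catalytic DMAP should keep the α-stereocentre of the acid intact.

Step 10
Reactants: 13 α-iodo enoate 2-methylbutanoate
Product: 14 ester-bearing allylboronate
Conditions: IZnCH2B(pin) (from ICH2B(pin), Zn dust, THF), Pd(PPh3)4 (5 mol %), THF, rt → 40 °C
Reagents that add atoms: (pinacolatoboryl)methylzinc iodide, I[Zn]CB1OC(C)(C)C(C)(C)O1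
Why: Negishi coupling of the alkenyl iodide with the borylmethylzinc reagent proceeds with retention and should give the configurationally stable allylboronate with C8 cis to CH2B.

Step 11
Reactants: 15 but-2-yne-1,4-diol
Product: 16 4-[(4-methoxybenzyl)oxy]but-2-yn-1-ol
Conditions: NaH (1 equiv), 4-methoxybenzyl chloride, Bu4NI (cat.), THF, 0 °C → rt
Reagents that add atoms: 4-methoxybenzyl chloride, COc1ccc(CCl)cc1
Why: Williamson monoalkylation of the symmetrical diol with one equivalent of base.

Step 12
Reactants: 16 4-[(4-methoxybenzyl)oxy]but-2-yn-1-ol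
Product: 17 4-[(4-methoxybenzyl)oxy]but-2-ynal
Conditions: MnO2, CH2Cl2, rt
Reagents that add atoms: none
Why: MnO2 oxidises the primary propargylic alcohol selectively to the ynal.

Step 13
Reactants: 14 ester-bearing allylboronate; 17 4-[(4-methoxybenzyl)oxy]but-2-ynal
Product: 19 cis-lactone propargyl PMB ether, via O-boryl syn adduct 18 (not isolated)
Conditions: Sc(OTf)3 (10 mol %), 4 Å MS, toluene, 0 °C → rt; then PPTS, 60 °C
Reagents that add atoms: none
Why: Lewis acid-catalysed allylboration through a closed six-membered chair transition state followed by lactonisation: C8 cis to CH2B gives the syn C6/C7 pair and hence the cis-lactone, and the aldehyde should be taken up on the face of C7=C11 anti to the C9 alkenyl branch of C8, with H8 in the alkene plane (allylic 1,3-strain) and the acyloxy group outside, which relates C6 and C7 to C8 as in the target.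

Step 14
Reactants: 19 cis-lactone propargyl PMB ether
Product: 20 cis-lactone propargylic alcohol
Conditions: DDQ, CH2Cl2/pH 7 buffer, 0 °C
Reagents that add atoms: none
Why: Oxidative cleavage of the 4-methoxybenzyl ether with DDQ, which leaves silyl ethers, esters and the lactone alone.

Step 15
Reactants: 20 cis-lactone propargylic alcohol
Product: 23 allenyl cis-lactone, via propargyl sulfonylhydrazine 21 (not isolated), via propargyl diazene 22 (not isolated)
Conditions: PPh3, DEAD, THF, −15 °C; then 2-nitrobenzenesulfonylhydrazide, −15 °C → rt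
Reagents that add atoms: none
Why: Myers allene synthesis: Mitsunobu N-alkylation of the sulfonylhydrazide, loss of the sulfinic acid and retro-ene loss of N2 from the propargyl diazene should deliver the terminal allene under neutral conditions below room temperature.

Step 16
Reactants: 23 allenyl cis-lactone
Product: 24 allenyl lactone primary alcohol
Conditions: HF·pyridine, pyridine, THF, 0 °C
Reagents that add atoms: none
Why: Pyridine-buffered HF·pyridine cleaves the primary silyl ether much faster than the hindered secondary allylic one.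

Step 17
Reactants: 24 allenyl lactone primary alcohol
Product: 25 amine-masked allenyl alcohol
Conditions: Me2NH (2 M in THF), THF, 0 °C → rt
Reagents that add atoms: dimethylamine, CNC
Why: Aza-Michael addition of dimethylamine masks the electron-poor methylene lactone for the nickel step; the new C11 centre is of no consequence because step 22 removes it.

Step 18
Reactants: 25 amine-masked allenyl alcohol
Product: 26 amine-masked allenyl aldehyde
Conditions: SO3·pyridine, DMSO, i-Pr2NEt, CH2Cl2, 0 °C
Reagents that add atoms: none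
Why: Parikh–Doering oxidation of the primary alcohol to the aldehyde, compatible with the tertiary amine, the allene and the β-silyloxy group.

Step 19
Reactants: 26 amine-masked allenyl aldehyde
Product: 28 macrocyclic C3 alcohol, via macrocyclic C3 triethylsilyl ether 27 (not isolated)
Conditions: Ni(cod)2 (30 mol %), IPr (1,3-bis(2,6-diisopropylphenyl)imidazol-2-ylidene, 30 mol %), Et3SiH (5 equiv), THF, rt, 26 added over 10 h (final 0.002 M); then PPTS (2 equiv), MeOH, 0 °C
Reagents that add atoms: none
Why: Proposed new method: zerovalent nickel carrying the carbene ligand binds the terminal C4=C15 π bond of the allene together with the C3 aldehyde and couples them by oxidative cyclisation (C3–C4 bond, oxanickelacycle whose carbon end is an allylnickel unit C15–C4–C5); Si–H σ-bond metathesis with Et3SiH and C–H reductive elimination at C15, the unsubstituted allyl terminus, then turn C15 into the methyl group, leave C4=C5 as the alkene and release the C3 silyl ether 27, which mild acid cleaves to 28. The closest known reaction type is the intermolecular nickel/N-heterocyclic carbene three-component coupling of monosubstituted allenes, aldehydes and silanes, which bonds the aldehyde to the central allene carbon and gives (Z)-2-methylallylic silyl ethers, and nickel-catalysed reductive macrocyclisations of ynals show that this kind of oxidative cyclisation closes rings of ten and more members. The ten-membered ring closes in the exo mode with respect to the C4=C15 bond (C15 stays outside the ring), C4=C5 becoming the endocyclic alkene; it should be cis because the chain from C6 reaches C4 on the face of the C4=C15 π bond that lies on the C6 side, which is also the (Z) sense the intermolecular reaction prefers. C3 is set by the macrocyclic transition state, in which the carbonyl oxygen is bound to nickel on the ring periphery and the C1 silyloxy group turns away from the carbonyl dipole (1,3-anti, 3S); should the C3 epimer form instead, the acetate of step 20 can be put on with inversion (Mitsunobu, AcOH) rather than with retention. The step needs chemoselectivity for allene plus aldehyde and ring closure over oligomerisation: the methylene lactone is masked as the amine adduct so that no electron-poor alkene competes for nickel, the only other alkene is trisubstituted, the cis-fused lactone places the C6 allene and the C7 side chain on one face so that the chain ends can meet, and 26 is added slowly at high dilution.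

Step 20
Reactants: 28 macrocyclic C3 alcohol
Product: 29 macrocyclic C3 acetate
Conditions: Ac2O, pyridine, DMAP (cat.), CH2Cl2, 0 °C → rt
Reagents that add atoms: acetic anhydride, CC(=O)OC(C)=O
Why: DMAP-catalysed acetylation of the only free hydroxyl group (C3) with retention.

Step 21
Reactants: 29 macrocyclic C3 acetate
Product: 30 amine-masked C1 alcohol
Conditions: HF·pyridine, THF, 0 °C → rt
Reagents that add atoms: none
Why: Fluoride-mediated cleavage of the remaining secondary silyl ether under acidic conditions that should not move the acetate.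

Step 22
Reactants: 30 amine-masked C1 alcohol
Product: 32 target CNP0282531.1, via trimethylammonium iodide 31 (not isolated)
Conditions: MeI, MeCN, rt; then aq. NaHCO3, CH2Cl2, rt
Reagents that add atoms: none
Why: Exhaustive methylation of the amine and mild base-induced β-elimination (retro-Michael of the ammonium salt) should regenerate the α-methylene lactone as the last operation.

**Compound list**

In the names below, TBS = tert-butyldimethylsilyl and "side chain A" = the (1R,2Z,4S)-4,6-bis(TBS-oxy)-3-methyl-1-{[(2R)-2-methylbutanoyl]oxy}hex-2-en-1-yl group on C7.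

1 | 3-[(tert-butyldimethylsilyl)oxy]propanal | O=CCCO[Si](C)(C)C(C)(C)C | starting material
2 | ethynylmagnesium bromide | C#C[Mg]Br | starting material
3 | (±)-5-[(tert-butyldimethylsilyl)oxy]pent-1-yn-3-ol | C#CC(O)CCO[Si](C)(C)C(C)(C)C | intermediate
4 | 5-[(tert-butyldimethylsilyl)oxy]pent-1-yn-3-one | C#CC(=O)CCO[Si](C)(C)C(C)(C)C | intermediate
5 | (S)-5-[(tert-butyldimethylsilyl)oxy]pent-1-yn-3-ol | C#C[C@@H](O)CCO[Si](C)(C)C(C)(C)C | intermediate
6 | (1Z,3S)-5-[(tert-butyldimethylsilyl)oxy]-1-iodo-2-methylpent-1-en-3-ol | I/C=C(\[C@H](CCO[Si](C)(C)C(C)(C)C)O)C | intermediate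
7 | (1Z,3S)-3,5-bis[(tert-butyldimethylsilyl)oxy]-1-iodo-2-methylpent-1-ene | I/C=C(\[C@H](CCO[Si](C)(C)C(C)(C)C)O[Si](C)(C)C(C)(C)C)C | intermediate
8 | (2Z,4S)-4,6-bis[(tert-butyldimethylsilyl)oxy]-3-methylhex-2-enal | O=C/C=C(\[C@H](CCO[Si](C)(C)C(C)(C)C)O[Si](C)(C)C(C)(C)C)C | intermediate
9 | methyl propiolate | C#CC(=O)OC | starting material
10 | methyl (4R,5Z,7S)-7,9-bis[(tert-butyldimethylsilyl)oxy]-4-hydroxy-6-methylnon-5-en-2-ynoate | COC(=O)C#C[C@@H](/C=C(\[C@H](CCO[Si](C)(C)C(C)(C)C)O[Si](C)(C)C(C)(C)C)C)O | intermediate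
11 | methyl (2Z,4R,5Z,7S)-7,9-bis[(tert-butyldimethylsilyl)oxy]-4-hydroxy-2-iodo-6-methylnona-2,5-dienoate | COC(=O)/C(I)=C/[C@@H](/C=C(\[C@H](CCO[Si](C)(C)C(C)(C)C)O[Si](C)(C)C(C)(C)C)C)O | intermediate
12 | (R)-2-methylbutanoic acid | CC[C@@H](C)C(=O)O | starting material
13 | methyl (2Z,4R,5Z,7S)-7,9-bis[(tert-butyldimethylsilyl)oxy]-2-iodo-6-methyl-4-{[(2R)-2-methylbutanoyl]oxy}nona-2,5-dienoate | COC(=O)/C(I)=C/[C@@H](/C=C(\[C@H](CCO[Si](C)(C)C(C)(C)C)O[Si](C)(C)C(C)(C)C)C)OC(=O)[C@H](C)CC | intermediate
14 | methyl (2E,4R,5Z,7S)-7,9-bis[(tert-butyldimethylsilyl)oxy]-6-methyl-4-{[(2R)-2-methylbutanoyl]oxy}-2-[(4,4,5,5-tetramethyl-1,3,2-dioxaborolan-2-yl)methyl]nona-2,5-dienoate (C8 cis to CH2B) | COC(=O)/C(CB1OC(C)(C)C(C)(C)O1)=C/[C@@H](/C=C(\[C@H](CCO[Si](C)(C)C(C)(C)C)O[Si](C)(C)C(C)(C)C)C)OC(=O)[C@H](C)CC | intermediate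
15 | but-2-yne-1,4-diol | OCC#CCO | starting material
16 | 4-[(4-methoxybenzyl)oxy]but-2-yn-1-ol | OCC#CCOCc1ccc(OC)cc1 | intermediate
17 | 4-[(4-methoxybenzyl)oxy]but-2-ynal | O=CC#CCOCc1ccc(OC)cc1 | intermediate
18 | open-chain allylboration adduct: methyl 2-methylene ester (C11=C13H2, C12 = CO2Me) with C6–O–B(pin); C6 bears 3-[(4-methoxybenzyl)oxy]prop-1-ynyl, C7 bears side chain A; C6/C7 syn | C=C(C(=O)OC)[C@@H]([C@@H](OB1OC(C)(C)C(C)(C)O1)C#CCOCc1ccc(OC)cc1)[C@@H](/C=C(\[C@H](CCO[Si](C)(C)C(C)(C)C)O[Si](C)(C)C(C)(C)C)C)OC(=O)[C@H](C)CC | intermediate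
19 | 6,7-cis α-methylene-γ-butyrolactone; C6 bears 3-[(4-methoxybenzyl)oxy]prop-1-ynyl, C7 bears side chain A | C=C1C(=O)O[C@@H](C#CCOCc2ccc(OC)cc2)[C@H]1[C@@H](/C=C(\[C@H](CCO[Si](C)(C)C(C)(C)C)O[Si](C)(C)C(C)(C)C)C)OC(=O)[C@H](C)CC | intermediate
20 | as 19, C6 bears 3-hydroxyprop-1-ynyl | C=C1C(=O)O[C@@H](C#CCO)[C@H]1[C@@H](/C=C(\[C@H](CCO[Si](C)(C)C(C)(C)C)O[Si](C)(C)C(C)(C)C)C)OC(=O)[C@H](C)CC | intermediate
21 | as 20, CH2–N(NH2)–SO2(2-nitrophenyl) in place of CH2OH | C=C1C(=O)O[C@@H](C#CCN(N)S(=O)(=O)c2ccccc2[N+](=O)[O-])[C@H]1[C@@H](/C=C(\[C@H](CCO[Si](C)(C)C(C)(C)C)O[Si](C)(C)C(C)(C)C)C)OC(=O)[C@H](C)CC | intermediate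
22 | as 20, CH2–N=NH in place of CH2OH (propargyl diazene) | C=C1C(=O)O[C@@H](C#CCN=N)[C@H]1[C@@H](/C=C(\[C@H](CCO[Si](C)(C)C(C)(C)C)O[Si](C)(C)C(C)(C)C)C)OC(=O)[C@H](C)CC | intermediate
23 | as 19, C6 bears propa-1,2-dienyl (C5=C4=C15H2) | C=C1C(=O)O[C@@H](C=C=C)[C@H]1[C@@H](/C=C(\[C@H](CCO[Si](C)(C)C(C)(C)C)O[Si](C)(C)C(C)(C)C)C)OC(=O)[C@H](C)CC | intermediate
24 | as 23, C3–OH free, C1–O-TBS kept | C=C1C(=O)O[C@@H](C=C=C)[C@H]1[C@@H](/C=C(\[C@H](CCO)O[Si](C)(C)C(C)(C)C)C)OC(=O)[C@H](C)CC | intermediate
25 | dimethylamine adduct of 24 (C13–NMe2, C11 epimers) | CN(C)CC1C(=O)O[C@@H](C=C=C)[C@H]1[C@@H](/C=C(\[C@H](CCO)O[Si](C)(C)C(C)(C)C)C)OC(=O)[C@H](C)CC | intermediate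
26 | C3 aldehyde of 25 | CN(C)CC1C(=O)O[C@@H](C=C=C)[C@H]1[C@@H](/C=C(\[C@H](CC=O)O[Si](C)(C)C(C)(C)C)C)OC(=O)[C@H](C)CC | intermediate
27 | ten-membered carbocycle, 4Z,9Z: C3–O-SiEt3, C1–O-TBS, C8–O-(R)-2-methylbutanoyl, 6,7-cis lactone with C13–NMe2 | CN(C)CC1C(=O)O[C@H]2/C=C(/C)[C@@H](O[Si](CC)(CC)CC)C[C@H](O[Si](C)(C)C(C)(C)C)/C(C)=C\[C@@H](OC(=O)[C@H](C)CC)[C@@H]12 | intermediate
28 | as 27, C3–OH free (3S) | CN(C)CC1C(=O)O[C@H]2/C=C(/C)[C@@H](O)C[C@H](O[Si](C)(C)C(C)(C)C)/C(C)=C\[C@@H](OC(=O)[C@H](C)CC)[C@@H]12 | intermediate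
29 | as 28, C3–OAc | CN(C)CC1C(=O)O[C@H]2/C=C(/C)[C@@H](OC(C)=O)C[C@H](O[Si](C)(C)C(C)(C)C)/C(C)=C\[C@@H](OC(=O)[C@H](C)CC)[C@@H]12 | intermediate
30 | as 29, C1–OH free | CN(C)CC1C(=O)O[C@H]2/C=C(/C)[C@@H](OC(C)=O)C[C@H](O)/C(C)=C\[C@@H](OC(=O)[C@H](C)CC)[C@@H]12 | intermediate
31 | trimethylammonium iodide of 30 | C[N+](C)(C)CC1C(=O)O[C@H]2/C=C(/C)[C@@H](OC(C)=O)C[C@H](O)/C(C)=C\[C@@H](OC(=O)[C@H](C)CC)[C@@H]12.[I-] | intermediate
32 | CNP0282531.1: (1S,3S,6S,7R,8R,4Z,9Z)-3-acetoxy-1-hydroxy-8-{[(2R)-2-methylbutanoyl]oxy}-4,10-dimethyl ten-membered carbocycle fused 6,7-cis to the 11(13)-methylene-12,6-lactone | C=C1C(=O)O[C@H]2/C=C(/C)[C@@H](OC(C)=O)C[C@H](O)/C(C)=C\[C@@H](OC(=O)[C@H](C)CC)[C@@H]12 | target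

**Totals**

Total steps: 22. Longest linear sequence: 20 (steps 1–10 and 13–22).

**Steps most likely to fail, with fallbacks**

1. Step 19 (proposed new method).
 - What may go wrong: zerovalent nickel may ionise the allenylic C6–O bond of the lactone or oligomerise the allene faster than it closes the ten-membered ring. Hydride may be delivered to C5 instead of C15, giving the exocyclic methylene isomer. The facial selectivity at C3 rests on the macrocyclic transition state alone.
 - Fallback with known chemistry (Nozaki–Hiyama–Kishi macrocyclisation of a (Z)-alkenyl iodide), setting out from boronate 14 and coming back at target 32. But-2-yn-1-ol is hydroaluminated with NaAlH2(OCH2CH2OMe)2 and iodinated to (Z)-3-iodobut-2-en-1-ol F1, which MnO2 oxidises to (Z)-3-iodobut-2-enal F2. Sc(OTf)3-catalysed allylboration of F2 with 14 should give the O-boryl syn adduct F3 and, with PPTS, the alkenyl iodide cis-lactone F4. HF·pyridine/pyridine frees the primary alcohol F5, and Dess–Martin oxidation gives the iodo aldehyde F6. CrCl2 with catalytic NiCl2 in DMSO/THF at high dilution should join C4 to C3 with retention of the alkene geometry to give the macrocyclic alcohol F7. Ac2O/DMAP gives the acetate F8, and HF·pyridine gives 32. Under divalent chromium the methylene lactone needs no mask.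

2. Step 13.
 - What may go wrong: the ester-deactivated allylboronate may add too slowly, so that the Lewis acid begins to strip silyl ethers or the reaction leaves the closed transition state, with loss of the syn relationship or of facial control by C8.
 - Fallback, setting out from iodide 13 and coming back at lactone 19. Stille coupling of 13 with Bu3SnCH2OH (Pd2(dba)3, AsPh3) should give the hydroxymethyl enoate F9. Appel bromination gives the (Z)-allylic bromide F10. An indium-mediated Barbier reaction of F10 with 17 in THF/H2O should give the syn hydroxy ester F11, which PPTS lactonises to 19.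

3. Step 7.
 - What may go wrong: Z to E isomerisation of enal 8 under the Lewis acidic zinc conditions, or insufficient facial control by the catalyst.
 - Fallback, setting out from 8 and coming back at 10. Methyl propiolate deprotonated with LiHMDS adds to 8 at −78 °C to give the C4-epimeric alcohols F12. Dess–Martin oxidation gives the ynone F13. Reduction with the (R)-CBS oxazaborolidine and catecholborane (alkenyl as the large group) should set 4R and return 10.

**Further compounds**

F1 | step 19 | (Z)-3-iodobut-2-en-1-ol | OC/C=C(/C)I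
F2 | step 19 | (Z)-3-iodobut-2-enal | O=C/C=C(/C)I
F3 | step 19 | open-chain O-boryl syn adduct, as 18 but C6 bears (Z)-2-iodoprop-1-enyl | C=C(C(=O)OC)[C@@H]([C@@H](OB1OC(C)(C)C(C)(C)O1)/C=C(/C)I)[C@@H](/C=C(\[C@H](CCO[Si](C)(C)C(C)(C)C)O[Si](C)(C)C(C)(C)C)C)OC(=O)[C@H](C)CC
F4 | step 19 | 6,7-cis α-methylene lactone, C6 bears (Z)-2-iodoprop-1-enyl, C7 bears side chain A | C=C1C(=O)O[C@@H](/C=C(/C)I)[C@H]1[C@@H](/C=C(\[C@H](CCO[Si](C)(C)C(C)(C)C)O[Si](C)(C)C(C)(C)C)C)OC(=O)[C@H](C)CC
F5 | step 19 | as F4, C3–OH free | C=C1C(=O)O[C@@H](/C=C(/C)I)[C@H]1[C@@H](/C=C(\[C@H](CCO)O[Si](C)(C)C(C)(C)C)C)OC(=O)[C@H](C)CC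
F6 | step 19 | C3 aldehyde of F5 | C=C1C(=O)O[C@@H](/C=C(/C)I)[C@H]1[C@@H](/C=C(\[C@H](CC=O)O[Si](C)(C)C(C)(C)C)C)OC(=O)[C@H](C)CC
F7 | step 19 | macrocyclic C3 alcohol with free methylene lactone and C1–O-TBS | C=C1C(=O)O[C@H]2/C=C(/C)[C@@H](O)C[C@H](O[Si](C)(C)C(C)(C)C)/C(C)=C\[C@@H](OC(=O)[C@H](C)CC)[C@@H]12
F8 | step 19 | C3 acetate of F7 | C=C1C(=O)O[C@H]2/C=C(/C)[C@@H](OC(C)=O)C[C@H](O[Si](C)(C)C(C)(C)C)/C(C)=C\[C@@H](OC(=O)[C@H](C)CC)[C@@H]12
F9 | step 13 | methyl (2E,4R,5Z,7S)-7,9-bis[(tert-butyldimethylsilyl)oxy]-2-(hydroxymethyl)-6-methyl-4-{[(2R)-2-methylbutanoyl]oxy}nona-2,5-dienoate | COC(=O)/C(CO)=C/[C@@H](/C=C(\[C@H](CCO[Si](C)(C)C(C)(C)C)O[Si](C)(C)C(C)(C)C)C)OC(=O)[C@H](C)CC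
F10 | step 13 | methyl (2Z,4R,5Z,7S)-2-(bromomethyl)-7,9-bis[(tert-butyldimethylsilyl)oxy]-6-methyl-4-{[(2R)-2-methylbutanoyl]oxy}nona-2,5-dienoate | COC(=O)/C(CBr)=C/[C@@H](/C=C(\[C@H](CCO[Si](C)(C)C(C)(C)C)O[Si](C)(C)C(C)(C)C)C)OC(=O)[C@H](C)CC
F11 | step 13 | open-chain syn hydroxy ester, as 18 with C6–OH | C=C(C(=O)OC)[C@@H]([C@@H](O)C#CCOCc1ccc(OC)cc1)[C@@H](/C=C(\[C@H](CCO[Si](C)(C)C(C)(C)C)O[Si](C)(C)C(C)(C)C)C)OC(=O)[C@H](C)CC
F12 | step 7 | methyl (4RS,5Z,7S)-7,9-bis[(tert-butyldimethylsilyl)oxy]-4-hydroxy-6-methylnon-5-en-2-ynoate (C4 epimers) | COC(=O)C#CC(O)/C=C(\[C@H](CCO[Si](C)(C)C(C)(C)C)O[Si](C)(C)C(C)(C)C)C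
F13 | step 7 | methyl (5Z,7S)-7,9-bis[(tert-butyldimethylsilyl)oxy]-6-methyl-4-oxonon-5-en-2-ynoate | COC(=O)C#CC(=O)/C=C(\[C@H](CCO[Si](C)(C)C(C)(C)C)O[Si](C)(C)C(C)(C)C)C
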